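1. A one-step world has starting material meeting partner and nothing else, and its ledger is the equivalents of partner. These runs also hold protic impurity, and I assumed that it takes partner one to one.

| setting | winter | spring | summer | flask |
|---|---|---|---|---|
| starting material | 0.099 M | 0.099 M | 0.099 M | 0.099 M |
| partner | 0.17 M | 0.37 M | 0.247 M | 0.247 M |
| protic impurity | 0.099 M | 0.099 M | 0.050 M | 0.0990 M |
| remark | run made earlier | run made earlier | run made earlier |  |
| time |  |  |  | 20 min |

- winter (time / min: over-reaction product / %, target / %, starting material / %): 2.00: 1.3, 13.4, 86.9; 4.00: 2.3, 21.3, 77.7; 10.0: 2.2, 38.1, 60.3; 25.0: 1.5, 60.5, 39.3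
- spring (time / min: over-reaction product / %, target / %, starting material / %): 2.00: 0.9, 19.8, 79.7; 4.00: 0.7, 38.0, 61.8; 10.0: 6.1, 64.7, 26.5; 25.0: 21.1, 77.7, 0.6
- summer (time / min: over-reaction product / %, target / %, starting material / %): 3.00: 0.4, 24.8, 74.1; 8.00: 3.5, 50.4, 44.8; 15.0: 9.0, 73.2, 19.6; 25.0: 15.3, 84.0, 2.6

(each reading ± 1 percentage point)

- where most of what was charged as starting material, at 20 min is found (over-reaction product / starting material / target)
- the largest share itself, whichever of these holds it, in percent of the starting material charged



2. I therefore carried 0.175, the flask's margin: the base-ten logarithm of partner minus impurity, over starting material. Above zero, the usable partner covers the starting material.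

3. For each unit of error in a charge's logarithm, the margin moves 1.67 for partner, 0.669 for impurity and 1 for starting material, so partner had to be known best. Time does not enter the margin, so I compared readings at one time.

4. The winter margin is −0.144 and the summer margin 0.299, with target at 60.5% and 84.0% at 25.0 min. A reading's scatter is 1 percentage point, against a gap of 23 points. Interpolating on the margin gave 77.4% at that time, so for the earlier 20 min I committed to target, somewhat below that figure.

5. The forecast, made to “interpolate rather than fit”, gave target at 73%.

6. The flask held 75.5% as target at 20 min.

    partner + target → over-reaction product (k = 0.00210 /M/s)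
    partner ⇌ dormant form (K = 0.590, k = 0.00130 /s)
    starting material + partner → target, rate k3*[starting material]^0.5*[partner]^0.5 (k = 0.00120 /s)
    partner + protic impurity → quenched reagent (k = 0.200 /M/s)

Target was then being made 5.57 times faster than used up, each step taken net. The flask's margin is positive, and at 20 min the flask held more partner, 0.0338 M, than starting material, 0.0179 M. With 0.40 M of starting material, the neighbour's margin is −0.432, which by the one-to-one count allows 37.0% of that starting material to react. Partner was the limiting reagent there, down to 0.57% of its charge with 0.00834 M of dormant form beside it, and that neighbour kept 66.6% as starting material.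

(All runs were computed from invented constants, and the scatter is random.)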